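**Strategy.** Ring A is cut through its oxygen bridge. The C3–O–C6 ether unit, flanked by the C1 gem-dimethyl carbon, is read as a five-membered cyclic carbonyl ylide, and the C4–C5 bridge as methyl methacrylate. One rhodium-catalysed operation on an acyclic 1-diazo-2,4-dione (C7 carried as a silyloxymethyl group) forms O–C3, C3–C4 and C5–C6, closes both rings of the 7-oxabicyclo[2.2.1]heptane and fixes the C3/C6 bridgeheads under chiral-catalyst control. C2 is then deoxygenated, the C5 ester is exchanged for the exo hydroxyl, and the polyene is built by C15 + C10 + C15 Wittig couplings. The triol ring B comes from (R)-phorenol by directed epoxidation and hydrolysis.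

Key step: step 4

Remark: ring A is numbered as in the carotenoid (C1 = CMe2, C3 and C6 = bridgeheads, C7 = exocyclic carbon on C6); exo means syn to the oxygen bridge.
Remark: an achiral dirhodium tetracarboxylate could give 11 only as a racemate, so a chiral one is used; the ligand enantiomer that favours the bridgehead configuration drawn is chosen by trial.
Remark: 11 is drawn as the C5 epimer with exo ester; the other C5 epimer is carried through identically, because step 9 destroys this centre.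
Remark: in step 18 the (R,R)-ruthenium complex is assumed to give the (R)-carbinol, by analogy with aryl alkyl ketones.
Remark: 22, 26, 30 and 35 are taken as purchased.

**Ring A and the C25 half (steps 1–17)**

Step 1
Reactants: 1 3,3-dimethylpentane-2,4-dione
Product: 4 1-hydroxy-3,3-dimethylpentane-2,4-dione, via silyl enol ether 2 (not isolated), via silyloxy dione 3 (not isolated)
Conditions: LiN(i-Pr)2 (1.05 equiv), THF, −78 °C; Me3SiCl, −78 °C to rt; pentane, filtration; mCPBA, CH2Cl2, 0 °C; 1 M HCl, THF, rt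
Reagents that add atoms: 3-chloroperoxybenzoic acid (mCPBA), OOC(=O)c1cccc(Cl)c1
Why: Rubottom oxidation: only the two equivalent acetyl methyls can be enolised, one equivalent of base gives the mono silyl enol ether, and its epoxidation, silyl shift and acid hydrolysis should give the α-hydroxy ketone without forming a stereocentre.

Step 2
Reactants: 4 1-hydroxy-3,3-dimethylpentane-2,4-dione; 5 tert-butyl(chloro)diphenylsilane
Product: 6 1-[(tert-butyldiphenylsilyl)oxy]-3,3-dimethylpentane-2,4-dione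
Conditions: imidazole, CH2Cl2, 0 °C to rt
Reagents that add atoms: none
Why: Imidazole-promoted silylation of the primary hydroxyl should trap the open hydroxy dione out of its hemiketal equilibrium under conditions too mild for retro-Claisen cleavage of the 2,2-disubstituted 1,3-diketone.

Step 3
Reactants: 6 1-[(tert-butyldiphenylsilyl)oxy]-3,3-dimethylpentane-2,4-dione
Product: 8 5-[(tert-butyldiphenylsilyl)oxy]-1-diazo-3,3-dimethylpentane-2,4-dione, via trifluoroacetyl trione 7 (not isolated)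
Conditions: LiN(SiMe3)2, THF, −78 °C; CF3CO2CH2CF3, −78 °C; 5% HCl work-up; 4-acetamidobenzenesulfonyl azide, Et3N, H2O (1 equiv), MeCN, rt
Reagents that add atoms: 4-acetamidobenzenesulfonyl azide, CC(=O)Nc1ccc(cc1)S(=O)(=O)N=[N+]=[N-]
Why: Deacylative (Regitz-type) diazo transfer: the methyl ketone is enolised kinetically in preference to the hindered, oxygen-bearing CH2OSi side, trifluoroacetylated, and the activated methylene then takes up the diazo group with loss of the trifluoroacetyl group.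

Step 4
Reactants: 8 5-[(tert-butyldiphenylsilyl)oxy]-1-diazo-3,3-dimethylpentane-2,4-dione; 9 methyl methacrylate
Product: 11 methyl (1S,2R,4S)-1-{[(tert-butyldiphenylsilyl)oxy]methyl}-2,6,6-trimethyl-5-oxo-7-oxabicyclo[2.2.1]heptane-2-carboxylate, via carbonyl ylide 10 (not isolated)
Conditions: Rh2(BPTV)4 (dirhodium tetrakis[N-benzene-fused-phthaloyl-valinate], 1 mol %, enantiomer as required for 11), 9 (5 equiv), PhCF3, 0 °C, slow addition of 8
Reagents that add atoms: none
Why: Loss of N2 from 8 gives a rhodium carbenoid at C3 that is attacked by the lone pair of the C6 ketone oxygen, and the cyclic carbonyl ylide 10 so formed adds across the C=C bond of 9 in a concerted suprafacial [3+2] step that makes C3–C4 and C5–C6. The closest known reaction type is the dirhodium-carboxylate-catalysed tandem ylide formation–dipolar cycloaddition of 1-diazo-2,4-diones with acrylates, together with its enantioselective variants that use chiral dirhodium carboxylates. Ring 1 (oxolan-3-one O–C3–C2–C1–C6) closes by intramolecular addition of the carbonyl oxygen to the carbenoid carbon, a five-membered closure assisted by the C1 gem-dimethyl group, and ring 2 (oxolane O–C3–C4–C5–C6) closes by the intermolecular cycloaddition, the two sharing the oxygen bridge of the bicycle. C3 and C6 are set together by the face of the planar ylide that the alkene reaches, which the chiral carboxylate ligands on the rhodium-associated ylide have to differentiate, whereas C5 follows the exo or endo placing of the ester and is not relied upon because step 9 planarises it. The step needs the regiochemistry C3-to-CH2 and C6-to-C(CH3)CO2Me, which the dipole polarity secures (C3 is the enolate-like terminus next to the C2 carbonyl, C6 the oxocarbenium-like one), and it needs the ylide to be trapped before 1,4-hydrogen shift or dimerisation, which excess 9, slow addition of 8 and the non-enolisable quaternary C1 secure.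

Step 5
Reactants: 11 methyl (1S,2R,4S)-1-{[(tert-butyldiphenylsilyl)oxy]methyl}-2,6,6-trimethyl-5-oxo-7-oxabicyclo[2.2.1]heptane-2-carboxylate
Product: 12 methyl (1S,2R,4S,5S)-1-{[(tert-butyldiphenylsilyl)oxy]methyl}-5-hydroxy-2,6,6-trimethyl-7-oxabicyclo[2.2.1]heptane-2-carboxylate (endo alcohol at C2 of ring A)
Conditions: NaBH4, MeOH, 0 °C
Reagents that add atoms: none
Why: Borohydride reduction takes the ketone and leaves the hindered tertiary ester; hydride is expected from the exo face (endo alcohol), but the new C2 centre is removed in step 7, so its configuration is immaterial.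

Step 6
Reactants: 12 methyl (1S,2R,4S,5S)-1-{[(tert-butyldiphenylsilyl)oxy]methyl}-5-hydroxy-2,6,6-trimethyl-7-oxabicyclo[2.2.1]heptane-2-carboxylate
Product: 13 methyl (1S,2R,4S,5S)-1-{[(tert-butyldiphenylsilyl)oxy]methyl}-2,6,6-trimethyl-5-{[(methylsulfanyl)carbonothioyl]oxy}-7-oxabicyclo[2.2.1]heptane-2-carboxylate
Conditions: NaH, imidazole (cat.), THF, 0 °C to rt; CS2; MeI
Reagents that add atoms: carbon disulfide, S=C=S; iodomethane, CI
Why: Standard S-methyl xanthate formation from the secondary alkoxide; the quaternary ester cannot enolise and the C2 and C5 substituents lie on different bridges, so no lactone can form.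

Step 7
Reactants: 13 methyl (1S,2R,4S,5S)-1-{[(tert-butyldiphenylsilyl)oxy]methyl}-2,6,6-trimethyl-5-{[(methylsulfanyl)carbonothioyl]oxy}-7-oxabicyclo[2.2.1]heptane-2-carboxylate
Product: 14 methyl (1S,2R,4R)-1-{[(tert-butyldiphenylsilyl)oxy]methyl}-2,6,6-trimethyl-7-oxabicyclo[2.2.1]heptane-2-carboxylate
Conditions: Bu3SnH (2 equiv, 0.3 M), AIBN (cat.), toluene, 100 °C
Reagents that add atoms: none
Why: Barton–McCombie deoxygenation: the secondary C2 radical is quenched by the concentrated stannane before it can open by β-scission of C1–C6, a β-alkoxy radical does not expel the bridge oxygen, and the C2 stereocentre disappears.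

Step 8
Reactants: 14 methyl (1S,2R,4R)-1-{[(tert-butyldiphenylsilyl)oxy]methyl}-2,6,6-trimethyl-7-oxabicyclo[2.2.1]heptane-2-carboxylate
Product: 15 (1S,2R,4R)-1-{[(tert-butyldiphenylsilyl)oxy]methyl}-2,6,6-trimethyl-7-oxabicyclo[2.2.1]heptane-2-carboxylic acid
Conditions: LiI, pyridine, reflux; 1 M HCl work-up
Reagents that add atoms: none
Why: Iodide dealkylates the methyl ester by SN2 attack at the methyl carbon, which avoids the shielded acyl carbon of this tertiary ester and leaves the silyl ether and the bridge untouched.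

Step 9
Reactants: 15 (1S,2R,4R)-1-{[(tert-butyldiphenylsilyl)oxy]methyl}-2,6,6-trimethyl-7-oxabicyclo[2.2.1]heptane-2-carboxylic acid
Product: 19 (1R,2R,4R)-1-{[(tert-butyldiphenylsilyl)oxy]methyl}-2,6,6-trimethyl-7-oxabicyclo[2.2.1]heptan-2-ol, via acid chloride 16 (not isolated), via thiohydroxamate ester 17 (not isolated), via hydroperoxide 18 (not isolated)
Conditions: (COCl)2, DMF (cat.), CH2Cl2, 0 °C to rt; 2-mercaptopyridine N-oxide sodium salt (C5H4NNaOS), DMAP (cat.), toluene, dark, rt; t-BuSH, O2, visible light, 10 °C; P(OMe)3, rt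
Reagents that add atoms: dioxygen, O=O
Why: Barton decarboxylative hydroxylation: the planar tertiary C5 radical should be trapped by O2 on the exo face, away from the endo methyl on C1 and along the usual exo trajectory of 2-norbornyl-type radicals, so the C–O bond is exo and the methyl endo whichever C5 epimer of 15 is used, and thiol hydrogen transfer followed by phosphite reduction gives the alcohol.

Step 10
Reactants: 19 (1R,2R,4R)-1-{[(tert-butyldiphenylsilyl)oxy]methyl}-2,6,6-trimethyl-7-oxabicyclo[2.2.1]heptan-2-ol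
Product: 20 (1R,2R,4R)-1-(hydroxymethyl)-2,6,6-trimethyl-7-oxabicyclo[2.2.1]heptan-2-ol
Conditions: Bu4NF, THF, rt to 40 °C
Reagents that add atoms: none
Why: Fluoride cleavage of the silyl ether frees the primary alcohol and touches no stereocentre.

Step 11
Reactants: 20 (1R,2R,4R)-1-(hydroxymethyl)-2,6,6-trimethyl-7-oxabicyclo[2.2.1]heptan-2-ol
Product: 21 (1S,2R,4R)-2-hydroxy-2,6,6-trimethyl-7-oxabicyclo[2.2.1]heptane-1-carbaldehyde
Conditions: Dess–Martin periodinane, pyridine, CH2Cl2, 0 °C to rt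
Reagents that add atoms: none
Why: Dess–Martin oxidation converts only the primary alcohol (the tertiary one cannot be oxidised), and the buffered, non-basic medium should avoid retro-aldol opening of the β-hydroxy aldehyde.

Step 12
Reactants: 21 (1S,2R,4R)-2-hydroxy-2,6,6-trimethyl-7-oxabicyclo[2.2.1]heptane-1-carbaldehyde; 22 ethyl (E)-4-(diethoxyphosphoryl)-3-methylbut-2-enoate
Product: 23 ethyl (2E,4E)-5-[(1S,2R,4R)-2-hydroxy-2,6,6-trimethyl-7-oxabicyclo[2.2.1]heptan-1-yl]-3-methylpenta-2,4-dienoate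
Conditions: 22 (1.6 equiv), LiN(SiMe3)2 (1.5 equiv), THF, −78 °C; 21, −78 to 0 °C
Reagents that add atoms: none
Why: Vinylogous Horner–Wadsworth–Emmons olefination forms C7=C8 with E geometry; the stabilised phosphonate anion, kept free of excess amide base, is too weak a base to ionise the tertiary alcohol and trigger retro-aldol cleavage, and any 9Z isomer is removed by chromatography.

Step 13
Reactants: 23 ethyl (2E,4E)-5-[(1S,2R,4R)-2-hydroxy-2,6,6-trimethyl-7-oxabicyclo[2.2.1]heptan-1-yl]-3-methylpenta-2,4-dienoate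
Product: 24 (2E,4E)-5-[(1S,2R,4R)-2-hydroxy-2,6,6-trimethyl-7-oxabicyclo[2.2.1]heptan-1-yl]-3-methylpenta-2,4-dien-1-ol
Conditions: i-Bu2AlH (3.5 equiv), CH2Cl2, −78 °C; Rochelle salt work-up
Reagents that add atoms: none
Why: 1,2-Reduction of the conjugated ester by the aluminium hydride gives the dienylic alcohol without touching the alkenes.

Step 14
Reactants: 24 (2E,4E)-5-[(1S,2R,4R)-2-hydroxy-2,6,6-trimethyl-7-oxabicyclo[2.2.1]heptan-1-yl]-3-methylpenta-2,4-dien-1-ol
Product: 25 {(2E,4E)-5-[(1S,2R,4R)-2-hydroxy-2,6,6-trimethyl-7-oxabicyclo[2.2.1]heptan-1-yl]-3-methylpenta-2,4-dien-1-yl}triphenylphosphonium bromide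
Conditions: PPh3·HBr, MeOH, rt
Reagents that add atoms: triphenylphosphine hydrobromide, [Br-].c1ccc(cc1)[PH+](c1ccccc1)c1ccccc1
Why: The primary dienylic alcohol ionises under the mild acid and the phosphine takes the unhindered terminal carbon, the standard entry to C15 Wittig salts; the bridge C6–O bond is protected from ionisation by the electron-withdrawing C5 hydroxyl next to it.

Step 15
Reactants: 25 {(2E,4E)-5-[(1S,2R,4R)-2-hydroxy-2,6,6-trimethyl-7-oxabicyclo[2.2.1]heptan-1-yl]-3-methylpenta-2,4-dien-1-yl}triphenylphosphonium bromide; 26 (2E,4E,6E)-2,7-dimethylocta-2,4,6-trienedial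
Product: 27 (2E,4E,6E,8E,10E,12E)-13-[(1S,2R,4R)-2-hydroxy-2,6,6-trimethyl-7-oxabicyclo[2.2.1]heptan-1-yl]-2,7,11-trimethyltrideca-2,4,6,8,10,12-hexaenal
Conditions: 26 (3 equiv), NaOMe, CH2Cl2/MeOH, 0 °C to rt, dark; then EtOAc, reflux (Z to E)
Reagents that add atoms: none
Why: Wittig olefination with an excess of the symmetrical dialdehyde should stop at mono-condensation (C11=C12), and the Z portion at the new bond equilibrates thermally to the E isomer.

Step 16
Reactants: 27 (2E,4E,6E,8E,10E,12E)-13-[(1S,2R,4R)-2-hydroxy-2,6,6-trimethyl-7-oxabicyclo[2.2.1]heptan-1-yl]-2,7,11-trimethyltrideca-2,4,6,8,10,12-hexaenal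
Product: 28 (2E,4E,6E,8E,10E,12E)-13-[(1S,2R,4R)-2-hydroxy-2,6,6-trimethyl-7-oxabicyclo[2.2.1]heptan-1-yl]-2,7,11-trimethyltrideca-2,4,6,8,10,12-hexaen-1-ol
Conditions: NaBH4, MeOH/THF, 0 °C, dark
Reagents that add atoms: none
Why: Borohydride reduces the polyenal in the 1,2-sense to the allylic alcohol.

Step 17
Reactants: 28 (2E,4E,6E,8E,10E,12E)-13-[(1S,2R,4R)-2-hydroxy-2,6,6-trimethyl-7-oxabicyclo[2.2.1]heptan-1-yl]-2,7,11-trimethyltrideca-2,4,6,8,10,12-hexaen-1-ol
Product: 29 {(2E,4E,6E,8E,10E,12E)-13-[(1S,2R,4R)-2-hydroxy-2,6,6-trimethyl-7-oxabicyclo[2.2.1]heptan-1-yl]-2,7,11-trimethyltrideca-2,4,6,8,10,12-hexaen-1-yl}triphenylphosphonium bromide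
Conditions: PPh3·HBr, CH2Cl2/MeOH, 0 °C to rt, dark
Reagents that add atoms: triphenylphosphine hydrobromide, [Br-].c1ccc(cc1)[PH+](c1ccccc1)c1ccccc1
Why: As in step 14, the polyenylic primary alcohol is converted into its phosphonium salt by ionisation and capture at the terminal carbon.

**Ring B, the C15 aldehyde (steps 18–26)**

Step 18
Reactants: 30 2,6,6-trimethylcyclohex-2-ene-1,4-dione
Product: 31 (R)-4-hydroxy-2,6,6-trimethylcyclohex-2-en-1-one
Conditions: RuCl[(R,R)-TsDPEN](p-cymene) (cat.), i-PrOH, rt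
Reagents that add atoms: none
Why: Noyori-type asymmetric transfer hydrogenation reduces the less hindered C4 carbonyl, not the doubly flanked C1 carbonyl, and the chiral ruthenium amide sets the carbinol centre by differentiating its alkenyl and alkyl sides.

Step 19
Reactants: 31 (R)-4-hydroxy-2,6,6-trimethylcyclohex-2-en-1-one
Product: 32 (R)-4-{[tert-butyl(dimethyl)silyl]oxy}-2,6,6-trimethylcyclohex-2-en-1-one
Conditions: t-BuMe2SiCl, imidazole, DMF, rt
Reagents that add atoms: tert-butyl(chloro)dimethylsilane, CC(C)(C)[Si](C)(C)Cl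
Why: Routine silylation of the secondary alcohol, which prevents redox isomerisation of the hydroxy enone in the next step.

Step 20
Reactants: 32 (R)-4-{[tert-butyl(dimethyl)silyl]oxy}-2,6,6-trimethylcyclohex-2-en-1-one
Product: 33 (4S,6R)-4-{[tert-butyl(dimethyl)silyl]oxy}-2,2,6-trimethylcyclohexan-1-one (cis; the C6 epimer serves equally)
Conditions: H2 (1 atm), Pd/C, EtOAc, rt
Reagents that add atoms: none
Why: Heterogeneous hydrogenation saturates the enone C=C, hydrogen arriving anti to the silyloxy group (cis product expected), and the new C6 centre is irrelevant because it is enolised in step 21.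

Step 21
Reactants: 33 (4S,6R)-4-{[tert-butyl(dimethyl)silyl]oxy}-2,2,6-trimethylcyclohexan-1-one
Product: 34 (4S)-4-{[tert-butyl(dimethyl)silyl]oxy}-2,6,6-trimethylcyclohex-1-en-1-yl trifluoromethanesulfonate
Conditions: LiN(i-Pr)2, THF, −78 to 0 °C; PhNTf2, −78 °C to rt
Reagents that add atoms: N-phenylbis(trifluoromethanesulfonimide), FC(F)(F)S(=O)(=O)N(c1ccccc1)S(=O)(=O)C(F)(F)F
Why: The ketone has a single enolisable position, so deprotonation and O-triflation give the tetrasubstituted enol triflate regiospecifically.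

Step 22
Reactants: 35 (E)-3-methylpent-2-en-4-yn-1-ol
Product: 36 (2E,4E)-3-methyl-5-(tributylstannyl)penta-2,4-dien-1-ol
Conditions: Bu3SnH, PdCl2(PPh3)2 (cat.), THF, 0 °C to rt
Reagents that add atoms: tributyltin hydride, CCCC[SnH](CCCC)CCCC
Why: Palladium-catalysed syn hydrostannation of the terminal alkyne places tin mainly on the terminal carbon with E geometry, and the internal regioisomer is removed by chromatography.

Step 23
Reactants: 34 (4S)-4-{[tert-butyl(dimethyl)silyl]oxy}-2,6,6-trimethylcyclohex-1-en-1-yl trifluoromethanesulfonate; 36 (2E,4E)-3-methyl-5-(tributylstannyl)penta-2,4-dien-1-ol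
Product: 38 (2E,4E)-5-[(4S)-4-hydroxy-2,6,6-trimethylcyclohex-1-en-1-yl]-3-methylpenta-2,4-dien-1-ol, via silyl trienol 37 (not isolated)
Conditions: Pd2(dba)3 (cat.), AsPh3, NMP, 50 °C; then Bu4NF, THF, rt
Reagents that add atoms: none
Why: Stille coupling with a weakly donating arsine ligand in a polar solvent, as needed for hindered cyclohexenyl triflates, joins C6 to C7 with retention of both alkene geometries, and fluoride added to the same flask removes the silyl group and precipitates the tin residue.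

Step 24
Reactants: 38 (2E,4E)-5-[(4S)-4-hydroxy-2,6,6-trimethylcyclohex-1-en-1-yl]-3-methylpenta-2,4-dien-1-ol
Product: 39 (2E,4E)-5-[(4S)-4-hydroxy-2,6,6-trimethylcyclohex-1-en-1-yl]-3-methylpenta-2,4-dienal
Conditions: MnO2 (activated), CH2Cl2, rt
Reagents that add atoms: none
Why: MnO2 oxidises only the dienylic primary alcohol and leaves the saturated secondary alcohol that is needed for the directed epoxidation.

Step 25
Reactants: 39 (2E,4E)-5-[(4S)-4-hydroxy-2,6,6-trimethylcyclohex-1-en-1-yl]-3-methylpenta-2,4-dienal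
Product: 40 (2E,4E)-5-[(1S,4R,6R)-4-hydroxy-2,2,6-trimethyl-7-oxabicyclo[4.1.0]heptan-1-yl]-3-methylpenta-2,4-dienal
Conditions: VO(acac)2 (cat.), t-BuOOH, toluene, rt
Reagents that add atoms: tert-butyl hydroperoxide, CC(C)(C)OO
Why: Hydroxyl-directed vanadium-catalysed epoxidation: the homoallylic C3 hydroxyl binds the metal and delivers oxygen to its own face of the electron-rich tetrasubstituted C5=C6 bond, which sets C5 and C6 (syn epoxide) and spares the electron-poor dienal.

Step 26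
Reactants: 40 (2E,4E)-5-[(1S,4R,6R)-4-hydroxy-2,2,6-trimethyl-7-oxabicyclo[4.1.0]heptan-1-yl]-3-methylpenta-2,4-dienal
Product: 41 (2E,4E)-3-methyl-5-[(1S,2S,4R)-1,2,4-trihydroxy-2,6,6-trimethylcyclohexyl]penta-2,4-dienal
Conditions: 0.1 M H2SO4, THF/H2O, 0 °C
Reagents that add atoms: water, O
Why: Acid-catalysed hydrolysis of the tetrasubstituted epoxide: the C5–O bond ionises because a C6 cation would be conjugated with the electron-poor dienal, and water enters at C5 anti to the leaving oxygen, so C6 keeps its oxygen cis to the C3 hydroxyl while C5 is inverted to give the trans-5,6-diol.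

**Final coupling**

Step 27
Reactants: 29 {(2E,4E,6E,8E,10E,12E)-13-[(1S,2R,4R)-2-hydroxy-2,6,6-trimethyl-7-oxabicyclo[2.2.1]heptan-1-yl]-2,7,11-trimethyltrideca-2,4,6,8,10,12-hexaen-1-yl}triphenylphosphonium bromide; 41 (2E,4E)-3-methyl-5-[(1S,2S,4R)-1,2,4-trihydroxy-2,6,6-trimethylcyclohexyl]penta-2,4-dienal
Product: 42 (all-E)-(3R,5R,6S,3'R,5'S,6'S)-3,6-epoxy-5,6,5',6'-tetrahydro-β,β-carotene-5,3',5',6'-tetrol (CNP0261804.1)
Conditions: NaOMe, CH2Cl2/MeOH, 0 °C to rt, dark; then EtOH, reflux, N2, dark (Z to E)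
Reagents that add atoms: none
Why: Wittig olefination joins C12' of the C25 salt to C11' of the aldehyde without exposing the acid-labile tertiary allylic alcohol of ring B to acid, and thermal equilibration converts the Z portion at the new bond into the all-E polyene while no stereocentre is touched.

**Compound list**

1 | 3,3-dimethylpentane-2,4-dione | CC(=O)C(C)(C)C(C)=O | starting material
2 | 3,3-dimethyl-4-[(trimethylsilyl)oxy]pent-4-en-2-one (silyl enol ether) | CC(=O)C(C)(C)C(=C)O[Si](C)(C)C | intermediate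
3 | 3,3-dimethyl-1-[(trimethylsilyl)oxy]pentane-2,4-dione (silyloxy dione) | CC(=O)C(C)(C)C(=O)CO[Si](C)(C)C | intermediate
4 | 1-hydroxy-3,3-dimethylpentane-2,4-dione | CC(=O)C(C)(C)C(=O)CO | intermediate
5 | tert-butyl(chloro)diphenylsilane | CC(C)(C)[Si](Cl)(c1ccccc1)c1ccccc1 | starting material
6 | 1-[(tert-butyldiphenylsilyl)oxy]-3,3-dimethylpentane-2,4-dione | CC(=O)C(C)(C)C(=O)CO[Si](c1ccccc1)(c1ccccc1)C(C)(C)C | intermediate
7 | 7-[(tert-butyldiphenylsilyl)oxy]-1,1,1-trifluoro-5,5-dimethylheptane-2,4,6-trione (trifluoroacetyl trione) | O=C(CC(=O)C(C)(C)C(=O)CO[Si](c1ccccc1)(c1ccccc1)C(C)(C)C)C(F)(F)F | intermediate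
8 | 5-[(tert-butyldiphenylsilyl)oxy]-1-diazo-3,3-dimethylpentane-2,4-dione | [N-]=[N+]=CC(=O)C(C)(C)C(=O)CO[Si](c1ccccc1)(c1ccccc1)C(C)(C)C | intermediate
9 | methyl methacrylate | COC(=O)C(C)=C | starting material
10 | carbonyl ylide: 5-{[(tert-butyldiphenylsilyl)oxy]methyl}-4,4-dimethyl-3-oxo-3,4-dihydro-2H-furan-1-ium-2-ide | O=C1[CH-][O+]=C(CO[Si](c2ccccc2)(c2ccccc2)C(C)(C)C)C1(C)C | intermediate
11 | methyl (1S,2R,4S)-1-{[(tert-butyldiphenylsilyl)oxy]methyl}-2,6,6-trimethyl-5-oxo-7-oxabicyclo[2.2.1]heptane-2-carboxylate (ester exo) | CC(C)(C)[Si](c1ccccc1)(c1ccccc1)OC[C@]12O[C@H](C(=O)C1(C)C)C[C@@]2(C)C(=O)OC | intermediate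
12 | methyl (1S,2R,4S,5S)-1-{[(tert-butyldiphenylsilyl)oxy]methyl}-5-hydroxy-2,6,6-trimethyl-7-oxabicyclo[2.2.1]heptane-2-carboxylate (5-OH endo) | CC(C)(C)[Si](c1ccccc1)(c1ccccc1)OC[C@]12O[C@H]([C@@H](O)C1(C)C)C[C@@]2(C)C(=O)OC | intermediate
13 | methyl (1S,2R,4S,5S)-1-{[(tert-butyldiphenylsilyl)oxy]methyl}-2,6,6-trimethyl-5-{[(methylsulfanyl)carbonothioyl]oxy}-7-oxabicyclo[2.2.1]heptane-2-carboxylate | CC(C)(C)[Si](c1ccccc1)(c1ccccc1)OC[C@]12O[C@H]([C@@H](OC(=S)SC)C1(C)C)C[C@@]2(C)C(=O)OC | intermediate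
14 | methyl (1S,2R,4R)-1-{[(tert-butyldiphenylsilyl)oxy]methyl}-2,6,6-trimethyl-7-oxabicyclo[2.2.1]heptane-2-carboxylate | CC(C)(C)[Si](c1ccccc1)(c1ccccc1)OC[C@]12O[C@H](CC1(C)C)C[C@@]2(C)C(=O)OC | intermediate
15 | (1S,2R,4R)-1-{[(tert-butyldiphenylsilyl)oxy]methyl}-2,6,6-trimethyl-7-oxabicyclo[2.2.1]heptane-2-carboxylic acid | CC(C)(C)[Si](c1ccccc1)(c1ccccc1)OC[C@]12O[C@H](CC1(C)C)C[C@@]2(C)C(=O)O | intermediate
16 | (1S,2R,4R)-1-{[(tert-butyldiphenylsilyl)oxy]methyl}-2,6,6-trimethyl-7-oxabicyclo[2.2.1]heptane-2-carbonyl chloride (acid chloride) | CC(C)(C)[Si](c1ccccc1)(c1ccccc1)OC[C@]12O[C@H](CC1(C)C)C[C@@]2(C)C(=O)Cl | intermediate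
17 | 2-thioxopyridin-1(2H)-yl (1S,2R,4R)-1-{[(tert-butyldiphenylsilyl)oxy]methyl}-2,6,6-trimethyl-7-oxabicyclo[2.2.1]heptane-2-carboxylate (thiohydroxamate ester) | CC(C)(C)[Si](c1ccccc1)(c1ccccc1)OC[C@]12O[C@H](CC1(C)C)C[C@@]2(C)C(=O)ON3C=CC=CC3=S | intermediate
18 | tert-butyl{[(1R,2R,4R)-2-hydroperoxy-2,6,6-trimethyl-7-oxabicyclo[2.2.1]heptan-1-yl]methoxy}diphenylsilane (hydroperoxide, exo) | CC(C)(C)[Si](c1ccccc1)(c1ccccc1)OC[C@]12O[C@H](CC1(C)C)C[C@@]2(C)OO | intermediate
19 | (1R,2R,4R)-1-{[(tert-butyldiphenylsilyl)oxy]methyl}-2,6,6-trimethyl-7-oxabicyclo[2.2.1]heptan-2-ol (OH exo) | CC(C)(C)[Si](c1ccccc1)(c1ccccc1)OC[C@]12O[C@H](CC1(C)C)C[C@@]2(C)O | intermediate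
20 | (1R,2R,4R)-1-(hydroxymethyl)-2,6,6-trimethyl-7-oxabicyclo[2.2.1]heptan-2-ol | OC[C@]12O[C@H](CC1(C)C)C[C@@]2(C)O | intermediate
21 | (1S,2R,4R)-2-hydroxy-2,6,6-trimethyl-7-oxabicyclo[2.2.1]heptane-1-carbaldehyde | O=C[C@]12O[C@H](CC1(C)C)C[C@@]2(C)O | intermediate
22 | ethyl (E)-4-(diethoxyphosphoryl)-3-methylbut-2-enoate | CCOC(=O)/C=C(C)/CP(=O)(OCC)OCC | starting material
23 | ethyl (2E,4E)-5-[(1S,2R,4R)-2-hydroxy-2,6,6-trimethyl-7-oxabicyclo[2.2.1]heptan-1-yl]-3-methylpenta-2,4-dienoate | CCOC(=O)/C=C(C)/C=C/[C@]12O[C@H](CC1(C)C)C[C@@]2(C)O | intermediate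
24 | (2E,4E)-5-[(1S,2R,4R)-2-hydroxy-2,6,6-trimethyl-7-oxabicyclo[2.2.1]heptan-1-yl]-3-methylpenta-2,4-dien-1-ol | OC/C=C(C)/C=C/[C@]12O[C@H](CC1(C)C)C[C@@]2(C)O | intermediate
25 | {(2E,4E)-5-[(1S,2R,4R)-2-hydroxy-2,6,6-trimethyl-7-oxabicyclo[2.2.1]heptan-1-yl]-3-methylpenta-2,4-dien-1-yl}triphenylphosphonium bromide | [Br-].C(/C=C(C)/C=C/[C@]12O[C@H](CC1(C)C)C[C@@]2(C)O)[P+](c3ccccc3)(c4ccccc4)c5ccccc5 | intermediate
26 | (2E,4E,6E)-2,7-dimethylocta-2,4,6-trienedial | O=C/C(C)=C/C=C/C=C(C)/C=O | starting material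
27 | (2E,4E,6E,8E,10E,12E)-13-[(1S,2R,4R)-2-hydroxy-2,6,6-trimethyl-7-oxabicyclo[2.2.1]heptan-1-yl]-2,7,11-trimethyltrideca-2,4,6,8,10,12-hexaenal | O=C/C(C)=C/C=C/C=C(C)/C=C/C=C(C)/C=C/[C@]12O[C@H](CC1(C)C)C[C@@]2(C)O | intermediate
28 | (2E,4E,6E,8E,10E,12E)-13-[(1S,2R,4R)-2-hydroxy-2,6,6-trimethyl-7-oxabicyclo[2.2.1]heptan-1-yl]-2,7,11-trimethyltrideca-2,4,6,8,10,12-hexaen-1-ol | OC/C(C)=C/C=C/C=C(C)/C=C/C=C(C)/C=C/[C@]12O[C@H](CC1(C)C)C[C@@]2(C)O | intermediate
29 | {(2E,4E,6E,8E,10E,12E)-13-[(1S,2R,4R)-2-hydroxy-2,6,6-trimethyl-7-oxabicyclo[2.2.1]heptan-1-yl]-2,7,11-trimethyltrideca-2,4,6,8,10,12-hexaen-1-yl}triphenylphosphonium bromide | [Br-].C(/C(C)=C/C=C/C=C(C)/C=C/C=C(C)/C=C/[C@]12O[C@H](CC1(C)C)C[C@@]2(C)O)[P+](c3ccccc3)(c4ccccc4)c5ccccc5 | intermediate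
30 | 2,6,6-trimethylcyclohex-2-ene-1,4-dione | CC1=CC(=O)CC(C)(C)C1=O | starting material
31 | (R)-4-hydroxy-2,6,6-trimethylcyclohex-2-en-1-one | CC1=C[C@H](O)CC(C)(C)C1=O | intermediate
32 | (R)-4-{[tert-butyl(dimethyl)silyl]oxy}-2,6,6-trimethylcyclohex-2-en-1-one | CC1=C[C@H](O[Si](C)(C)C(C)(C)C)CC(C)(C)C1=O | intermediate
33 | (4S,6R)-4-{[tert-butyl(dimethyl)silyl]oxy}-2,2,6-trimethylcyclohexan-1-one | O=C1[C@H](C)C[C@H](O[Si](C)(C)C(C)(C)C)CC1(C)C | intermediate
34 | (4S)-4-{[tert-butyl(dimethyl)silyl]oxy}-2,6,6-trimethylcyclohex-1-en-1-yl trifluoromethanesulfonate | CC1=C(OS(=O)(=O)C(F)(F)F)C(C)(C)C[C@@H](O[Si](C)(C)C(C)(C)C)C1 | intermediate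
35 | (E)-3-methylpent-2-en-4-yn-1-ol | OC/C=C(C)/C#C | starting material
36 | (2E,4E)-3-methyl-5-(tributylstannyl)penta-2,4-dien-1-ol | OC/C=C(C)/C=C/[Sn](CCCC)(CCCC)CCCC | intermediate
37 | (2E,4E)-5-[(4S)-4-{[tert-butyl(dimethyl)silyl]oxy}-2,6,6-trimethylcyclohex-1-en-1-yl]-3-methylpenta-2,4-dien-1-ol (silyl trienol) | CC1=C(/C=C/C(C)=C/CO)C(C)(C)C[C@@H](O[Si](C)(C)C(C)(C)C)C1 | intermediate
38 | (2E,4E)-5-[(4S)-4-hydroxy-2,6,6-trimethylcyclohex-1-en-1-yl]-3-methylpenta-2,4-dien-1-ol | CC1=C(/C=C/C(C)=C/CO)C(C)(C)C[C@@H](O)C1 | intermediate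
39 | (2E,4E)-5-[(4S)-4-hydroxy-2,6,6-trimethylcyclohex-1-en-1-yl]-3-methylpenta-2,4-dienal | CC1=C(/C=C/C(C)=C/C=O)C(C)(C)C[C@@H](O)C1 | intermediate
40 | (2E,4E)-5-[(1S,4R,6R)-4-hydroxy-2,2,6-trimethyl-7-oxabicyclo[4.1.0]heptan-1-yl]-3-methylpenta-2,4-dienal (epoxide syn to the hydroxyl) | O=C/C=C(C)/C=C/[C@]1(O2)C(C)(C)C[C@@H](O)C[C@]12C | intermediate
41 | (2E,4E)-3-methyl-5-[(1S,2S,4R)-1,2,4-trihydroxy-2,6,6-trimethylcyclohexyl]penta-2,4-dienal | O=C/C=C(C)/C=C/[C@]1(O)C(C)(C)C[C@@H](O)C[C@]1(C)O | intermediate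
42 | (all-E)-(3R,5R,6S,3'R,5'S,6'S)-3,6-epoxy-5,6,5',6'-tetrahydro-β,β-carotene-5,3',5',6'-tetrol | CC(/C=C/C=C(C)/C=C/[C@]12O[C@H](CC1(C)C)C[C@@]2(C)O)=C\C=C\C=C(C)\C=C\C=C(C)\C=C\[C@]1(O)C(C)(C)C[C@@H](O)C[C@]1(C)O | target

**Step count and risks**

Total step count: 27. Longest linear sequence: 18 steps (steps 1–17 and 27); the ring B branch (steps 18–26) has 9 steps.

Steps most likely to fail:

1. Step 4. The ylide may leave the chiral rhodium centre before the alkene adds, so that the two faces of the dipole are not told apart. Fallback: give up catalyst control and resolve. Setting out from 8, the same cascade with achiral Rh2(OAc)4 in CH2Cl2 and excess 9 should give 11 as a racemate, that is together with its mirror image, methyl (1R,2S,4R)-1-{[(tert-butyldiphenylsilyl)oxy]methyl}-2,6,6-trimethyl-5-oxo-7-oxabicyclo[2.2.1]heptane-2-carboxylate F1. The two are separated by preparative chromatography on a cellulose tris(3,5-dimethylphenylcarbamate) phase, and the route is rejoined at 11.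

2. Step 9. The planar C5 radical may be captured on the endo face, or the hindered acid may enter the radical chain poorly. Fallback: replace the radical by a stereoretentive two-electron shift, which holds for the exo acid as drawn (any C5 epimer being removed at the stage of 14). Setting out from 15, excess MeLi in Et2O should give the methyl ketone 1-[(1S,2R,4R)-1-{[(tert-butyldiphenylsilyl)oxy]methyl}-2,6,6-trimethyl-7-oxabicyclo[2.2.1]heptan-2-yl]ethan-1-one F2. Baeyer–Villiger oxidation with CF3CO3H/Na2HPO4 in CH2Cl2 moves the tertiary C5 to oxygen with retention and gives (1R,2R,4R)-1-{[(tert-butyldiphenylsilyl)oxy]methyl}-2,6,6-trimethyl-7-oxabicyclo[2.2.1]heptan-2-yl acetate F3. LiAlH4 in Et2O at 0 °C removes the acetyl group and comes back to the route at 19.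

3. Step 26. The epoxide may ionise at C6 and not at C5, which would lead to furanoid 5,8-ethers, closure of a 3,6-ether or loss of the C6 configuration. Fallback: do the epoxide chemistry on the C13 enone, where a C6 cation would be conjugated directly with the carbonyl group and is suppressed, and add the last two chain carbons afterwards.
   - Setting out from 34, Heck coupling with but-3-en-2-one (Pd(OAc)2, PPh3, Et3N, DMF, 75 °C) gives (E)-4-[(4S)-4-{[tert-butyl(dimethyl)silyl]oxy}-2,6,6-trimethylcyclohex-1-en-1-yl]but-3-en-2-one F4.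
   - Bu4NF in THF gives (E)-4-[(4S)-4-hydroxy-2,6,6-trimethylcyclohex-1-en-1-yl]but-3-en-2-one F5.
   - VO(acac)2/t-BuOOH gives the syn epoxide (E)-4-[(1S,4R,6R)-4-hydroxy-2,2,6-trimethyl-7-oxabicyclo[4.1.0]heptan-1-yl]but-3-en-2-one F6.
   - Dilute H2SO4 in THF/H2O gives (E)-4-[(1S,2S,4R)-1,2,4-trihydroxy-2,6,6-trimethylcyclohexyl]but-3-en-2-one F7.
   - Horner–Wadsworth–Emmons reaction with diethyl (cyanomethyl)phosphonate (NaH, THF; the 9Z isomer is removed by chromatography) gives (2E,4E)-3-methyl-5-[(1S,2S,4R)-1,2,4-trihydroxy-2,6,6-trimethylcyclohexyl]penta-2,4-dienenitrile F8.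
   - i-Bu2AlH in CH2Cl2 at −78 °C, then mild hydrolysis of the aldimine, comes back to the route at 41.

**Further compounds**

F1 | step 4 | methyl (1R,2S,4R)-1-{[(tert-butyldiphenylsilyl)oxy]methyl}-2,6,6-trimethyl-5-oxo-7-oxabicyclo[2.2.1]heptane-2-carboxylate (enantiomer of 11) | CC(C)(C)[Si](c1ccccc1)(c1ccccc1)OC[C@@]12O[C@@H](C(=O)C1(C)C)C[C@]2(C)C(=O)OC
F2 | step 9 | 1-[(1S,2R,4R)-1-{[(tert-butyldiphenylsilyl)oxy]methyl}-2,6,6-trimethyl-7-oxabicyclo[2.2.1]heptan-2-yl]ethan-1-one | CC(C)(C)[Si](c1ccccc1)(c1ccccc1)OC[C@]12O[C@H](CC1(C)C)C[C@@]2(C)C(C)=O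
F3 | step 9 | (1R,2R,4R)-1-{[(tert-butyldiphenylsilyl)oxy]methyl}-2,6,6-trimethyl-7-oxabicyclo[2.2.1]heptan-2-yl acetate | CC(C)(C)[Si](c1ccccc1)(c1ccccc1)OC[C@]12O[C@H](CC1(C)C)C[C@@]2(C)OC(C)=O
F4 | step 26 | (E)-4-[(4S)-4-{[tert-butyl(dimethyl)silyl]oxy}-2,6,6-trimethylcyclohex-1-en-1-yl]but-3-en-2-one | CC(=O)/C=C/C1=C(C)C[C@H](O[Si](C)(C)C(C)(C)C)CC1(C)C
F5 | step 26 | (E)-4-[(4S)-4-hydroxy-2,6,6-trimethylcyclohex-1-en-1-yl]but-3-en-2-one | CC(=O)/C=C/C1=C(C)C[C@H](O)CC1(C)C
F6 | step 26 | (E)-4-[(1S,4R,6R)-4-hydroxy-2,2,6-trimethyl-7-oxabicyclo[4.1.0]heptan-1-yl]but-3-en-2-one | CC(=O)/C=C/[C@]1(O2)C(C)(C)C[C@@H](O)C[C@]12C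
F7 | step 26 | (E)-4-[(1S,2S,4R)-1,2,4-trihydroxy-2,6,6-trimethylcyclohexyl]but-3-en-2-one | CC(=O)/C=C/[C@]1(O)C(C)(C)C[C@@H](O)C[C@]1(C)O
F8 | step 26 | (2E,4E)-3-methyl-5-[(1S,2S,4R)-1,2,4-trihydroxy-2,6,6-trimethylcyclohexyl]penta-2,4-dienenitrile | N#C/C=C(C)/C=C/[C@]1(O)C(C)(C)C[C@@H](O)C[C@]1(C)O
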